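**Assumption:** compounds 1, 9 and 11 are bought; methyl (R)-glycidate (L-serine series) is the only chiral input. The route has not been run; selectivities quoted are expectations from analogous reactions.

## Retrosynthetic overview

1. Target 20 ⇐ tris-MOM flavan 19 (deprotection) ⇐ 2,3-trans-flavan-3-ol 17 by Barton–McCombie removal of a relay oxygen at C3.
2. Pyran ring ⇐ Pd-catalysed intramolecular aryl C–O coupling of chloro-alcohol 15, with retention at C2. This is the only ring built (step 13); the A and B rings are purchased arenes.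
3. C1'–C2 bond and the C2 stereocentre ⇐ Felkin–Anh addition of the aryl-lithium from bromide 8 to (R)-α-silyloxy aldehyde 14. The C3 centre of 14 is bought as methyl (R)-glycidate and opened by the A-ring aryl-copper.
4. B ring 8 ⇐ 2-bromo-4,5-dihydroxybenzaldehyde. The key step is an aromatic Claisen [3,3] rearrangement of a 1,1-dimethylallyl ether, which forges the C3'–prenyl bond; the C2' prenyl grows from the CHO carbon.

## Route

**Step 1**
Reactants: 1, 2-bromo-4,5-dihydroxybenzaldehyde
Product: 2, 2-bromo-5-hydroxy-4-(methoxymethoxy)benzaldehyde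
Conditions: MOMCl (1.05 equiv), K2CO3, acetone, 0 °C → rt
Reagents that add atoms: chloromethyl methyl ether, COCCl
Why: Selective Williamson O-alkylation of the more acidic phenol para to the formyl group.

**Step 2**
Reactants: 2, 2-bromo-5-hydroxy-4-(methoxymethoxy)benzaldehyde
Product: 3, 2-bromo-4-(methoxymethoxy)-5-[(2-methylbut-3-en-2-yl)oxy]benzaldehyde
Conditions: tert-butyl 2-methylbut-3-en-2-yl carbonate, Pd(PPh3)4 (2 mol%), THF, 0 °C → rt
Reagents that add atoms: tert-butyl 2-methylbut-3-en-2-yl carbonate, CC(C)(C)OC(=O)OC(C)(C)C=C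
Why: Tsuji–Trost O-allylation; the phenoxide attacks the substituted terminus of the π-(1,1-dimethylallyl)Pd complex to give the tertiary ether, and the aryl bromide is inert at this temperature.

**Step 3 (key step)**
Reactants: 3, 2-bromo-4-(methoxymethoxy)-5-[(2-methylbut-3-en-2-yl)oxy]benzaldehyde
Product: 4, 6-bromo-3-hydroxy-4-(methoxymethoxy)-2-(3-methylbut-2-en-1-yl)benzaldehyde
Conditions: PhMe, 120 °C, sealed tube
Reagents that add atoms: none
Why: Aromatic Claisen [3,3]-sigmatropic rearrangement to the only free ortho carbon, with allylic inversion turning the 1,1-dimethylallyl ether into the C-prenyl group, followed by rearomatisation.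

**Step 4**
Reactants: 4, 6-bromo-3-hydroxy-4-(methoxymethoxy)-2-(3-methylbut-2-en-1-yl)benzaldehyde
Product: 5, 6-bromo-3,4-bis(methoxymethoxy)-2-(3-methylbut-2-en-1-yl)benzaldehyde
Conditions: NaH, MOMCl, DMF, 0 °C → rt
Reagents that add atoms: chloromethyl methyl ether, COCCl
Why: Williamson protection of the hindered phenol before organometallic steps.

**Step 5**
Reactants: 5, 6-bromo-3,4-bis(methoxymethoxy)-2-(3-methylbut-2-en-1-yl)benzaldehyde
Product: 6, [6-bromo-3,4-bis(methoxymethoxy)-2-(3-methylbut-2-en-1-yl)phenyl]methanol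
Conditions: NaBH4, MeOH/THF, 0 °C
Reagents that add atoms: none
Why: Chemoselective borohydride reduction of the aldehyde.

**Step 6**
Reactants: 6, [6-bromo-3,4-bis(methoxymethoxy)-2-(3-methylbut-2-en-1-yl)phenyl]methanol
Product: 7, 1-bromo-2-(bromomethyl)-4,5-bis(methoxymethoxy)-3-(3-methylbut-2-en-1-yl)benzene
Conditions: CBr4, PPh3, CH2Cl2, 0 °C; used directly
Reagents that add atoms: carbon tetrabromide, BrC(Br)(Br)Br
Why: Appel bromination under neutral conditions tolerates the MOM ethers and the prenyl alkene.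

**Step 7**
Reactants: 7, 1-bromo-2-(bromomethyl)-4,5-bis(methoxymethoxy)-3-(3-methylbut-2-en-1-yl)benzene
Product: 8, 1-bromo-4,5-bis(methoxymethoxy)-2,3-bis(3-methylbut-2-en-1-yl)benzene
Conditions: 2-methylprop-1-enylmagnesium bromide, CuI (10 mol%), THF, −30 → 0 °C
Reagents that add atoms: 2-methylprop-1-en-1-ylmagnesium bromide, CC(C)=C[Mg]Br
Why: Cu-catalysed sp2–sp3 cross-coupling at the benzylic bromide builds the second prenyl group; the aryl bromide does not react without Pd or Ni.

**Step 8**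
Reactants: 9, 4-bromo-3-chlorophenol
Product: 10, 1-bromo-2-chloro-4-(methoxymethoxy)benzene
Conditions: MOMCl, i-Pr2NEt, CH2Cl2, 0 °C → rt
Reagents that add atoms: chloromethyl methyl ether, COCCl
Why: Phenol protection ahead of Grignard formation.

**Step 9**
Reactants: 10, 1-bromo-2-chloro-4-(methoxymethoxy)benzene (1.3 equiv); 11, methyl (2R)-oxirane-2-carboxylate (methyl (R)-glycidate)
Product: 12, methyl (2R)-3-[2-chloro-4-(methoxymethoxy)phenyl]-2-hydroxypropanoate
Conditions: Mg, LiCl, THF, rt (ArMgBr from the C–Br bond); then CuI (10 mol%), 11, THF, −40 → −10 °C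
Reagents that add atoms: none
Why: Cu-catalysed aryl-Grignard opening of the glycidate at the terminal CH2 leaves the purchased stereocentre untouched (R retained).

**Step 10**
Reactants: 12, methyl (2R)-3-[2-chloro-4-(methoxymethoxy)phenyl]-2-hydroxypropanoate
Product: 13, methyl (2R)-3-[2-chloro-4-(methoxymethoxy)phenyl]-2-[(triisopropylsilyl)oxy]propanoate
Conditions: TIPSOTf, 2,6-lutidine, CH2Cl2, 0 °C
Reagents that add atoms: triisopropylsilyl triflate, CC(C)[Si](C(C)C)(C(C)C)OS(=O)(=O)C(F)(F)F
Why: Silylation gives a bulky, non-chelating, migration-resistant group for the Felkin step.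

**Step 11**
Reactants: 13, methyl (2R)-3-[2-chloro-4-(methoxymethoxy)phenyl]-2-[(triisopropylsilyl)oxy]propanoate
Product: 14, (2R)-3-[2-chloro-4-(methoxymethoxy)phenyl]-2-[(triisopropylsilyl)oxy]propanal
Conditions: DIBAL-H (1.1 equiv), CH2Cl2, −78 °C; Rochelle salt work-up; used crude
Reagents that add atoms: none
Why: Low-temperature DIBAL half-reduction of the α-silyloxy ester stops at the aldehyde without epimerisation.

**Step 12**
Reactants: 8, 1-bromo-4,5-bis(methoxymethoxy)-2,3-bis(3-methylbut-2-en-1-yl)benzene (1.2 equiv); 14, (2R)-3-[2-chloro-4-(methoxymethoxy)phenyl]-2-[(triisopropylsilyl)oxy]propanal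
Product: 15, (1S,2R)-1-[4,5-bis(methoxymethoxy)-2,3-bis(3-methylbut-2-en-1-yl)phenyl]-3-[2-chloro-4-(methoxymethoxy)phenyl]-2-[(triisopropylsilyl)oxy]propan-1-ol
Conditions: 8, t-BuLi (2 equiv), THF, −78 °C; then 14, −78 °C; chromatographic removal of the minor syn epimer
Reagents that add atoms: none
Why: Br/Li exchange then Felkin–Anh 1,2-addition, in which the α-OTIPS group sits anti to the incoming aryl-lithium so the purchased centre sets the new carbinol as 1S (anti, about 5:1 expected).

**Step 13**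
Reactants: 15, the (1S,2R)-chloro-alcohol above
Product: 16, (2S,3R)-2-[4,5-bis(methoxymethoxy)-2,3-bis(3-methylbut-2-en-1-yl)phenyl]-7-(methoxymethoxy)-3-[(triisopropylsilyl)oxy]chromane (2,3-trans)
Conditions: RockPhos Pd G3 (3 mol%) [or Pd(OAc)2 / 2-(di-tert-butylphosphino)-1,1'-binaphthyl], Cs2CO3, PhMe, 80 °C
Reagents that add atoms: none
Why: Intramolecular Buchwald–Hartwig C–O coupling closes the pyran ring without breaking the carbinol C–O bond, so C2 is retained.

**Step 14**
Reactants: 16, the (2S,3R)-silyl ether above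
Product: 17, (2S,3R)-2-[4,5-bis(methoxymethoxy)-2,3-bis(3-methylbut-2-en-1-yl)phenyl]-7-(methoxymethoxy)chroman-3-ol
Conditions: TBAF, THF, rt
Reagents that add atoms: none
Why: Fluoride desilylation frees only the C3 hydroxyl; MOM ethers and alkenes are inert.

**Step 15**
Reactants: 17, the (2S,3R)-flavan-3-ol above
Product: 18, O-[(2S,3R)-2-[4,5-bis(methoxymethoxy)-2,3-bis(3-methylbut-2-en-1-yl)phenyl]-7-(methoxymethoxy)chroman-3-yl] 1H-imidazole-1-carbothioate
Conditions: 1,1'-thiocarbonyldiimidazole, DMAP (cat.), PhMe, 80 °C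
Reagents that add atoms: 1,1'-thiocarbonyldiimidazole, S=C(n1ccnc1)n1ccnc1
Why: Thioacylation of the secondary alcohol gives the Barton–McCombie precursor.

**Step 16**
Reactants: 18, the imidazolyl thiocarbonate above
Product: 19, (2R)-2-[4,5-bis(methoxymethoxy)-2,3-bis(3-methylbut-2-en-1-yl)phenyl]-7-(methoxymethoxy)chromane
Conditions: n-Bu3SnH (3 equiv, ≥0.2 M), AIBN (cat.), PhMe, 100 °C
Reagents that add atoms: none
Why: Barton–McCombie radical deoxygenation removes the relay C3 oxygen while C2 is untouched (the descriptor changes S→R only through CIP priorities); concentrated tin hydride outruns radical cyclisation onto the prenyl group or aryl shift.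

**Step 17**
Reactants: 19, the (2R)-tris-MOM flavan above
Product: 20, (+)-(2R)-kazinol I, 4-[(2R)-7-hydroxy-3,4-dihydro-2H-chromen-2-yl]-5,6-bis(3-methylbut-2-en-1-yl)benzene-1,2-diol
Conditions: 3 M aq. HCl/MeOH (degassed), rt, Ar
Reagents that add atoms: none
Why: Mild acid hydrolysis of the three aryl MOM acetals; short reaction time at rt limits prenyl–phenol cyclisation and ionisation at C2.

## Compound list

1 | 2-bromo-4,5-dihydroxybenzaldehyde | O=Cc1cc(O)c(O)cc1Br | starting material
2 | 2-bromo-5-hydroxy-4-(methoxymethoxy)benzaldehyde | O=Cc1cc(O)c(OCOC)cc1Br | intermediate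
3 | 2-bromo-4-(methoxymethoxy)-5-[(2-methylbut-3-en-2-yl)oxy]benzaldehyde | O=Cc1cc(OC(C)(C)C=C)c(OCOC)cc1Br | intermediate
4 | 6-bromo-3-hydroxy-4-(methoxymethoxy)-2-(3-methylbut-2-en-1-yl)benzaldehyde | O=Cc1c(CC=C(C)C)c(O)c(OCOC)cc1Br | intermediate
5 | 6-bromo-3,4-bis(methoxymethoxy)-2-(3-methylbut-2-en-1-yl)benzaldehyde | O=Cc1c(CC=C(C)C)c(OCOC)c(OCOC)cc1Br | intermediate
6 | [6-bromo-3,4-bis(methoxymethoxy)-2-(3-methylbut-2-en-1-yl)phenyl]methanol | OCc1c(CC=C(C)C)c(OCOC)c(OCOC)cc1Br | intermediate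
7 | 1-bromo-2-(bromomethyl)-4,5-bis(methoxymethoxy)-3-(3-methylbut-2-en-1-yl)benzene | BrCc1c(CC=C(C)C)c(OCOC)c(OCOC)cc1Br | intermediate
8 | 1-bromo-4,5-bis(methoxymethoxy)-2,3-bis(3-methylbut-2-en-1-yl)benzene | CC(C)=CCc1c(Br)cc(OCOC)c(OCOC)c1CC=C(C)C | intermediate
9 | 4-bromo-3-chlorophenol | Oc1ccc(Br)c(Cl)c1 | starting material
10 | 1-bromo-2-chloro-4-(methoxymethoxy)benzene | COCOc1ccc(Br)c(Cl)c1 | intermediate
11 | methyl (2R)-oxirane-2-carboxylate | COC(=O)[C@H]1CO1 | starting material (chiral)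
12 | methyl (2R)-3-[2-chloro-4-(methoxymethoxy)phenyl]-2-hydroxypropanoate | COC(=O)[C@H](O)Cc1ccc(OCOC)cc1Cl | intermediate
13 | methyl (2R)-3-[2-chloro-4-(methoxymethoxy)phenyl]-2-[(triisopropylsilyl)oxy]propanoate | COC(=O)[C@H](O[Si](C(C)C)(C(C)C)C(C)C)Cc1ccc(OCOC)cc1Cl | intermediate
14 | (2R)-3-[2-chloro-4-(methoxymethoxy)phenyl]-2-[(triisopropylsilyl)oxy]propanal | O=C[C@H](O[Si](C(C)C)(C(C)C)C(C)C)Cc1ccc(OCOC)cc1Cl | intermediate
15 | (1S,2R)-1-[4,5-bis(methoxymethoxy)-2,3-diprenylphenyl]-3-[2-chloro-4-(methoxymethoxy)phenyl]-2-[(triisopropylsilyl)oxy]propan-1-ol | O[C@@H](c1cc(OCOC)c(OCOC)c(CC=C(C)C)c1CC=C(C)C)[C@H](O[Si](C(C)C)(C(C)C)C(C)C)Cc1ccc(OCOC)cc1Cl | intermediate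
16 | (2S,3R)-2-[4,5-bis(methoxymethoxy)-2,3-diprenylphenyl]-7-(methoxymethoxy)-3-[(triisopropylsilyl)oxy]chromane | COCOc1ccc2C[C@@H](O[Si](C(C)C)(C(C)C)C(C)C)[C@H](c3cc(OCOC)c(OCOC)c(CC=C(C)C)c3CC=C(C)C)Oc2c1 | intermediate
17 | (2S,3R)-2-[4,5-bis(methoxymethoxy)-2,3-diprenylphenyl]-7-(methoxymethoxy)chroman-3-ol | COCOc1ccc2C[C@@H](O)[C@H](c3cc(OCOC)c(OCOC)c(CC=C(C)C)c3CC=C(C)C)Oc2c1 | intermediate
18 | O-[(2S,3R)-2-[4,5-bis(methoxymethoxy)-2,3-diprenylphenyl]-7-(methoxymethoxy)chroman-3-yl] 1H-imidazole-1-carbothioate | COCOc1ccc2C[C@@H](OC(=S)n3ccnc3)[C@H](c4cc(OCOC)c(OCOC)c(CC=C(C)C)c4CC=C(C)C)Oc2c1 | intermediate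
19 | (2R)-2-[4,5-bis(methoxymethoxy)-2,3-diprenylphenyl]-7-(methoxymethoxy)chromane | COCOc1ccc2CC[C@H](c3cc(OCOC)c(OCOC)c(CC=C(C)C)c3CC=C(C)C)Oc2c1 | intermediate
20 | (+)-(2R)-kazinol I | CC(C)=CCc1c([C@H]2CCc3ccc(O)cc3O2)cc(O)c(O)c1CC=C(C)C | target

("prenyl" = 3-methylbut-2-en-1-yl.)

## Summary

**Total steps:** 17.
**Longest linear sequence:** 13 (steps 1–7, then 12–17); the A-ring/C3 branch is steps 8–11.

**Three steps most likely to fail, with fallbacks**

- **Step 13 (Pd C–O ring closure).** The hindered vicinal-silyloxy alkoxide may undergo silyl migration, giving a dihydrobenzofuran, or β-hydride elimination, giving the ketone. Fallback: form O1–C2 by intramolecular Mitsunobu instead. Use the A-ring partner as the 3-silyloxy-7-MOM-dihydrocoumarin (from 1-bromo-2,4-bis(MOM-oxy)benzene and glycidate, then acid lactonisation), open it with the aryl-lithium from 8 to a keto-phenol, reduce, and close with PPh3/DIAD. This inverts C2, so the glycidate enantiomer and reductant are chosen to match.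
- **Step 12 (Felkin addition).** The selectivity is only moderate and the aldehyde is sensitive. Fallback: start from methyl (S)-glycidate, make the Weinreb amide, acylate the aryl-lithium from 8 to the α-silyloxy ketone and reduce with L-Selectride. Felkin hydride delivery gives the (1S,2S) syn alcohol, which closes to the 2,3-cis flavan-3-ol with the same C2 configuration and converges on 19 after deoxygenation.
- **Step 17 (acidic MOM removal).** The ortho-prenyl phenol can cyclise to a chroman, or C2 can ionise. Fallback: redesign the protection so the last step is buffered fluoride. Carry the phenols as TBS ethers and the relay C3–OH as a TES ether removed with PPTS/MeOH before the Barton step, then finish with TBAF/AcOH.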